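**Retrosynthetic overview**
- Ring A is opened at C7–C8 and ring C at O1–C8a/C4a=C8a: the target becomes an (S)-δ-hydroxy-3,5-diketo tert-butyl ester plus a two-carbon amide acetal that supplies C8a and C8.
- The diketo ester comes from a Claisen condensation: γ-carbanion of tert-butyl 2-prenylacetoacetate (C4a, C5, C6 with prenyl, C7) onto an (S)-β-hydroxy ester (C2, C3, C4).
- The (S)-β-hydroxy ester comes from asymmetric transfer hydrogenation of the commercial aryl β-keto ester; the prenylacetoacetate from tert-butyl acetoacetate and prenyl bromide.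
- Ring order: the dihydropyranone ring C closes first (O1–C8a, stereocentre carried in from the alcohol), then the phloroglucinol ring A closes by acylketene benzannulation, both in the last flask. The prenyl carbon lies between the two carbons that become phenols, so only the 6-prenyl isomer can form.

Assumption: the prenyl-bearing carbon of the ester chain in 5, 6, 8 and 9 is carried as a mixture of epimers/enol tautomers (it becomes aromatic C6), and the alkene geometry of 8 is left open.

**Route**

Step 1
Reactants: 1 ethyl 3-(4-methoxyphenyl)-3-oxopropanoate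
Product: 2 ethyl (3S)-3-hydroxy-3-(4-methoxyphenyl)propanoate
Conditions: RuCl(p-cymene)[(S,S)-TsDPEN] (1 mol%), HCO2H/Et3N 5:2, DMF, 40 °C
Reagents that add atoms: none
Why: Noyori–Ikariya asymmetric transfer hydrogenation of an aryl ketone; the (S,S)-catalyst delivers hydride to the face that gives the (S)-benzylic alcohol (same sense as acetophenone to (S)-1-phenylethanol), and this C–O stereocentre later becomes C2 without ever being broken.

Step 2
Reactants: 3 tert-butyl 3-oxobutanoate; 4 1-bromo-3-methylbut-2-ene (prenyl bromide)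
Product: 5 tert-butyl 2-acetyl-5-methylhex-4-enoate
Conditions: NaH (1.0 equiv), THF, 0 °C to rt, 3 in 1.3-fold excess
Reagents that add atoms: none
Why: Acetoacetic ester alkylation (SN2 of the sodium enolate on the allylic bromide), with excess 3 suppressing dialkylation; no stereocentre of consequence is formed.

Step 3
Reactants: 5 tert-butyl 2-acetyl-5-methylhex-4-enoate; 2 ethyl (3S)-3-hydroxy-3-(4-methoxyphenyl)propanoate
Product: 6 tert-butyl (7S)-7-hydroxy-7-(4-methoxyphenyl)-2-(3-methylbut-2-en-1-yl)-3,5-dioxoheptanoate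
Conditions: 5 (3 equiv), LDA (6 equiv), THF, −78 to 0 °C; then 2 (1 equiv), −78 to 0 °C; AcOH then pH 7 buffer, no contact with stronger acid, used crude or after Et3N-deactivated silica
Reagents that add atoms: none
Why: Crossed Claisen condensation of the γ-carbanion of the β-keto ester dianion (Weiler dianion) with the ethyl ester, where one equivalent of dianion deprotonates the hydroxyl, one acylates and one deprotonates the product; the carbinol centre is not touched and retro-aldol of the lithium alkoxide is slow at these temperatures.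

Step 4
Reactants: 6 tert-butyl (7S)-7-hydroxy-7-(4-methoxyphenyl)-2-(3-methylbut-2-en-1-yl)-3,5-dioxoheptanoate; 7 1,1-dimethoxy-N,N-dimethylethan-1-amine (N,N-dimethylacetamide dimethyl acetal)
Product: 11 (2S)-5,7-dihydroxy-2-(4-methoxyphenyl)-6-(3-methylbut-2-en-1-yl)-2,3-dihydro-4H-chromen-4-one, via enaminone 8 (not isolated), via dihydropyranone 9 (not isolated), via acylketene 10 (not isolated)
Conditions: 7 (1.2 equiv), PhMe, 4 Å MS, rt to 70 °C, N2 sweep; then xylenes, 135 °C, 0.01 M, same flask
Reagents that add atoms: none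
Why: Proposed new method: the amide acetal condenses at the doubly activated C4 methylene between the two ketones to give enaminone 8, the (S)-hydroxyl displaces dimethylamine by oxa-conjugate addition–elimination to close dihydropyranone 9 (the C–O stereocentre is only carried along), and above about 110 °C the tert-butyl β-keto ester loses tert-butanol to acylketene 10, whose dienol tautomer (ring methyl enolised onto the acyl oxygen) closes by 6π-electrocyclisation or C-acylation of the exocyclic enol ether and tautomerises to the phloroglucinol ring; the closest known reactions are amide-acetal construction of 5-acyl-2,3-dihydro-4H-pyran-4-ones from δ-hydroxy-β-dicarbonyls, thermal acylketene generation from tert-butyl β-keto esters, and dienylketene electrocyclisation in Danheiser-type benzannulation.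

**Compound list**

1 | ethyl 3-(4-methoxyphenyl)-3-oxopropanoate | COc1ccc(C(=O)CC(=O)OCC)cc1 | starting material
2 | ethyl (3S)-3-hydroxy-3-(4-methoxyphenyl)propanoate | COc1ccc([C@@H](O)CC(=O)OCC)cc1 | intermediate
3 | tert-butyl 3-oxobutanoate | CC(=O)CC(=O)OC(C)(C)C | starting material
4 | 1-bromo-3-methylbut-2-ene | CC(C)=CCBr | starting material
5 | tert-butyl 2-acetyl-5-methylhex-4-enoate | CC(=O)C(CC=C(C)C)C(=O)OC(C)(C)C | intermediate
6 | tert-butyl (7S)-7-hydroxy-7-(4-methoxyphenyl)-2-(3-methylbut-2-en-1-yl)-3,5-dioxoheptanoate | COc1ccc([C@@H](O)CC(=O)CC(=O)C(CC=C(C)C)C(=O)OC(C)(C)C)cc1 | intermediate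
7 | 1,1-dimethoxy-N,N-dimethylethan-1-amine | COC(C)(OC)N(C)C | starting material
8 | tert-butyl (7S)-4-[1-(dimethylamino)ethylidene]-7-hydroxy-7-(4-methoxyphenyl)-2-(3-methylbut-2-en-1-yl)-3,5-dioxoheptanoate | COc1ccc([C@@H](O)CC(=O)C(=C(C)N(C)C)C(=O)C(CC=C(C)C)C(=O)OC(C)(C)C)cc1 | intermediate
9 | tert-butyl 2-{[(2S)-2-(4-methoxyphenyl)-6-methyl-4-oxo-3,4-dihydro-2H-pyran-5-yl]carbonyl}-5-methylhex-4-enoate | COc1ccc([C@@H]2CC(=O)C(C(=O)C(CC=C(C)C)C(=O)OC(C)(C)C)=C(C)O2)cc1 | intermediate
10 | 2-{[(2S)-2-(4-methoxyphenyl)-6-methyl-4-oxo-3,4-dihydro-2H-pyran-5-yl]carbonyl}-5-methylhexa-1,4-dien-1-one | COc1ccc([C@@H]2CC(=O)C(C(=O)C(CC=C(C)C)=C=O)=C(C)O2)cc1 | intermediate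
11 | (2S)-5,7-dihydroxy-2-(4-methoxyphenyl)-6-(3-methylbut-2-en-1-yl)-2,3-dihydro-4H-chromen-4-one | COc1ccc([C@@H]2CC(=O)c3c(cc(O)c(CC=C(C)C)c3O)O2)cc1 | target

**Totals**

Total step count: 4. Longest linear sequence: 3 (1 → 2 → 6 → 11, or 3 → 5 → 6 → 11).

**Steps most likely to fail, with fallbacks**

Step 4 is the most likely to fail. The ketene closure onto the enolised ring methyl is unprecedented. The ketene could instead be trapped reversibly at oxygen, or form before ring C has closed, which would give a 4-hydroxy-2-pyranone. Traces of acid could also cyclodehydrate 6 to the isomeric 6-substituted dihydropyranone. The fallback sets out from 9 and returns at 11. The first stage is stopped at 70 °C and the dihydropyranone 9 is isolated. Its tert-butyl ester is cleaved without protic acid (TMSOTf, 2,6-lutidine, CH2Cl2, −20 °C, then pH 7 buffer) to 2-{[(2S)-2-(4-methoxyphenyl)-6-methyl-4-oxo-3,4-dihydro-2H-pyran-5-yl]carbonyl}-5-methylhex-4-enoic acid F1. This acid is activated cold with carbonyldiimidazole as the acyl imidazolide 1-(imidazol-1-yl)-3-[(2S)-2-(4-methoxyphenyl)-6-methyl-4-oxo-3,4-dihydro-2H-pyran-5-yl]-2-(3-methylbut-2-en-1-yl)propane-1,3-dione F2. Soft enolisation (MgCl2, Et3N, MeCN, 0 °C) then closes F2 onto the ring methyl. This is a low-temperature ionic C-acylation in place of the thermal fragmentation, and it gives 11 after tautomerisation.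

Step 3 is the second risk. The free lithium alkoxide of 2 may undergo partial retro-aldol (eroding ee) or enolise instead of being acylated, and 6 is acid-sensitive. The fallback sets out from 2 and returns at 6. Compound 2 is converted with MeNHOMe·HCl and iPrMgCl into (3S)-3-hydroxy-N-methoxy-3-(4-methoxyphenyl)-N-methylpropanamide F3. F3 is silylated (TESCl, imidazole) to (3S)-N-methoxy-3-(4-methoxyphenyl)-N-methyl-3-[(triethylsilyl)oxy]propanamide F4. The dianion of 5 (1.2 equiv) is acylated by F4 through the stable chelated tetrahedral intermediate to give tert-butyl (7S)-7-(4-methoxyphenyl)-2-(3-methylbut-2-en-1-yl)-3,5-dioxo-7-[(triethylsilyl)oxy]heptanoate F5. The silyl group is removed with pyridine-buffered HF·pyridine at 0 °C to give 6.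

Step 1 is the third risk. The electron-rich aryl ketone reduces slowly and the ee may fall short. The fallback sets out from 1 and returns at 2. Compound 1 is reduced with NaBH4 in EtOH at 0 °C to racemic ethyl 3-hydroxy-3-(4-methoxyphenyl)propanoate F6. F6 is resolved with Burkholderia cepacia lipase and vinyl acetate in MTBE to about 52% conversion. The enzyme acetylates the (R)-alcohol to ethyl (3R)-3-(acetyloxy)-3-(4-methoxyphenyl)propanoate F7, and the unreacted (S)-alcohol 2 is separated by chromatography (at most 50% yield).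

Further compounds
F1 | step 4 | 2-{[(2S)-2-(4-methoxyphenyl)-6-methyl-4-oxo-3,4-dihydro-2H-pyran-5-yl]carbonyl}-5-methylhex-4-enoic acid | COc1ccc([C@@H]2CC(=O)C(C(=O)C(CC=C(C)C)C(=O)O)=C(C)O2)cc1
F2 | step 4 | 1-(imidazol-1-yl)-3-[(2S)-2-(4-methoxyphenyl)-6-methyl-4-oxo-3,4-dihydro-2H-pyran-5-yl]-2-(3-methylbut-2-en-1-yl)propane-1,3-dione | COc1ccc([C@@H]2CC(=O)C(C(=O)C(CC=C(C)C)C(=O)n3ccnc3)=C(C)O2)cc1
F3 | step 3 | (3S)-3-hydroxy-N-methoxy-3-(4-methoxyphenyl)-N-methylpropanamide | COc1ccc([C@@H](O)CC(=O)N(C)OC)cc1
F4 | step 3 | (3S)-N-methoxy-3-(4-methoxyphenyl)-N-methyl-3-[(triethylsilyl)oxy]propanamide | COc1ccc([C@@H](O[Si](CC)(CC)CC)CC(=O)N(C)OC)cc1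
F5 | step 3 | tert-butyl (7S)-7-(4-methoxyphenyl)-2-(3-methylbut-2-en-1-yl)-3,5-dioxo-7-[(triethylsilyl)oxy]heptanoate | COc1ccc([C@@H](O[Si](CC)(CC)CC)CC(=O)CC(=O)C(CC=C(C)C)C(=O)OC(C)(C)C)cc1
F6 | step 1 | racemic ethyl 3-hydroxy-3-(4-methoxyphenyl)propanoate | COc1ccc(C(O)CC(=O)OCC)cc1
F7 | step 1 | ethyl (3R)-3-(acetyloxy)-3-(4-methoxyphenyl)propanoate | COc1ccc([C@H](OC(C)=O)CC(=O)OCC)cc1
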